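A small charge of incoming ligand, 0.0525 M on 0.035 M of starting complex in west, is 1.50 equivalents, and I kept books on where each ligand goes.

common to all: starting complex 0.035 M
- blue: incoming ligand 0.030 M; run made earlier
- amber: incoming ligand 0.045 M; run made earlier
- ochre: incoming ligand 0.047 M; run made earlier
- east: incoming ligand 0.0350 M; time 4.0 d
- north: incoming ligand 0.0420 M; time 4.0 d
- west: incoming ligand 0.0525 M; time 4.0 d

| run | time / d | complex with one exchanged / % | complex with three exchanged / % | starting complex / % |
|---|---|---|---|---|
| blue | 0.333 | 12.0 | 0.4 | 61.7 |
| blue | 0.625 | 11.0 | 0.2 | 55.1 |
| blue | 1.04 | 10.5 | 1.2 | 53.6 |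
| blue | 2.00 | 11.1 | 0.3 | 52.2 |
| blue | 4.00 | 11.2 | 0.1 | 52.3 |
| amber | 0.833 | 9.5 | 1.5 | 36.9 |
| amber | 1.67 | 8.2 | 0 | 34.6 |
| amber | 2.50 | 7.0 | 0.6 | 34.4 |
| amber | 3.00 | 8.0 | 0.3 | 34.6 |
| amber | 4.00 | 8.2 | 0 | 34.2 |
| ochre | 0.333 | 11.1 | 0.6 | 45.5 |
| ochre | 0.625 | 9.2 | 0 | 38.4 |
| ochre | 1.04 | 8.1 | 0.2 | 34.3 |
| ochre | 2.00 | 8.6 | 0 | 32.5 |
| ochre | 4.00 | 7.2 | 0 | 32.4 |

(readings scatter by 0.5 percentage points)

- a reading or a percentage of complex with three exchanged counts all its forms, free or not

1. which of these holds the largest part of the starting complex at the end of east (complex with one exchanged / starting complex / complex with three exchanged / complex with two exchanged)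
2. which of these holds the largest part of the starting complex at the end of north (complex with one exchanged / starting complex / complex with three exchanged / complex with two exchanged)
3. which of these holds the largest part of the starting complex at the end of west (complex with one exchanged / starting complex / complex with three exchanged / complex with two exchanged)
4. amount of complex with one exchanged at the end of west, in percent of the starting complex charged

The earlier runs went flat with starting complex left: blue read 52.2%, then 52.3%. So I treated incoming ligand as the limiting reagent and booked its whole charge, e equivalents, in three entries, as fractions of the starting complex charged.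

The first entry is complex with one exchanged, a = r·m, where m is the starting complex left and r is the standing ratio, complex with one exchanged over starting complex at the last reading, averaged over the runs: 0.225. I assumed that both exchanges draw on the same free ligand and looked for a ratio that stayed put from run to run, and the readings gave 0.214, 0.240 and 0.222 from blue to ochre.

The second entry is the remainder D = 1 − m − a, at two ligands each. The third is the gap g, the ligand those two entries leave unbooked: 1.51% in blue, 5.17% in amber and 6.29% in ochre, as readings. Complex with three exchanged read near zero at the last readings, so I booked g as a third ligand on something unread that sits inside D, which leaves b = D − g for complex with two exchanged.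

The books close at m = (2 − e + g)/(2 + r). With the gap of the nearest run, east gave m = 45.6% against b = 42.6%, north 38.3% against 47.9%, and west 25.3% against 62.7%, with a = 5.70%.

The forecast named starting complex, complex with two exchanged and complex with two exchanged for east, north and west, and put complex with one exchanged in west at 7%, above my figure, noting that “The ratio of complex with one exchanged to starting complex barely changes with ligand”.

The flasks gave starting complex on top in east, complex with two exchanged in north and complex with two exchanged in west, with 6.11% of complex with one exchanged in west.

    starting complex + incoming ligand → leaving ligand + complex with one exchanged (k = 0.0629 M⁻¹ min⁻¹)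
    complex with three exchanged ⇌ isomer of the product (K = 0.738, k = 0.00149 min⁻¹)
    complex with three exchanged → over-reaction product (k = 0.00523 min⁻¹)
    complex with two exchanged + incoming ligand → leaving ligand + complex with three exchanged (k = 0.0116 M⁻¹ min⁻¹)
    complex with one exchanged + incoming ligand → leaving ligand + complex with two exchanged (k = 0.330 M⁻¹ min⁻¹)
    crystals ⇌ complex with three exchanged, rate k6*(cs6 - [complex with three exchanged]) while solid is left; crystals form when [complex with three exchanged] > cs6 (solubility = 22.0 mM, k = 1.50 min⁻¹)

West also held 8.12% of over-reaction product, which stands in my books as the unread entry. Its 26.0% of starting complex times r gives 5.85% of complex with one exchanged. The neighbour charged with 0.021 M of starting complex ended with 2.11% of it, so r gives 0.475% there, and that flask held 0.496%.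

The readings stem from a simulated flask from invented constants; scatter was added.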